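The numbers in the tables stem from a simulated flask on assumed constants.

| setting | north | east | south-east | south-west | south |
|---|---|---|---|---|---|
| E | 0.500 M | 0.500 M | 1.50 M | 0.500 M | 0.100 M |
| Z | 0.500 M | 0.250 M | 0.500 M | 0.500 M | 0.100 M |
| X |  |  |  | 0.250 M |  |
| time |  |  |  |  | 5.8 h |

- north run (time / h: [E] / M): 0.33: 0.309; 1.0: 0.187; 1.9: 0.129; 3.0: 0.090; 4.3: 0.067; 5.8: 0.046
- east run (time / h: [E] / M): 0.33: 0.383; 1.0: 0.287; 1.9: 0.219; 3.0: 0.182; 4.3: 0.141; 5.8: 0.108
- south-east run (time / h: [E] / M): 0.33: 1.082; 1.0: 0.903; 1.9: 0.780; 3.0: 0.665; 4.3: 0.551; 5.8: 0.442
- south-west run (time / h: [E] / M): 0.33: 0.310; 1.0: 0.187; 1.9: 0.126; 3.0: 0.092; 4.3: 0.064; 5.8: 0.042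

(each reading ± 0.003 M)

- Overall: E + Z -> X.
- Constant volume, constant temperature.
- "The second partner" is Z.
- An order is taken over about fifteen percent of the charge, up and down.

* apparent order in [E] of the starting rate, round the charge of the north run (the rate where two percent of its E have turned into X) (one fixed amount of X, the same in the runs compared)
* apparent order in [Z] of the starting rate, round the charge of the north run (the rate where two percent of its E have turned into X)
* E in the south run at 5.8 h, as a share of the E charged

The east run does what its written equation forbids. E + Z → X cannot remove more E than the Z charged, yet by 5.8 h this run has lost 78.4% of its E, with Z, the limiting reagent there, charged at half of E.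

Two chemists dispute what this means for the south run. The first says E leaves with Z, and the extra loss is a side matter. The second says E has a Z-free route that counts where little Z is charged.

I read both pulls, a pull being the share of E lost per hour. The south-east run is charged with E at 3.00 times Z. Late in that run, E falls from 44.3% to 29.5% of its charge between 3.0 h and 5.8 h. I take that as the Z-free pull, 0.146 h⁻¹.

The first east interval gives the Z pull. I remove the Z-free pull from the loss there and divide by the mean Z, which gives 3.46 L mol⁻¹ h⁻¹.

The two pulls are equal at one Z level. Written as a fraction of the Z charged, that level is the crossing share 42.2% for the south run. Below it, the Z-free route takes E faster than Z does.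

The first chemist reckons the south run with Z alone. Z pull at the charge, times 5.8 h, comes to 2.00. Dividing the charge by one plus that leaves 33.3%.

The second multiplies that share by the Z-free survival of 42.9%, and by my reckoning gets 14.3%. The forecast, the second chemist's own, is slightly higher: 15% left, with orders 1 in E and 0.9 in Z. Its ground: “The E loss exceeds the Z charged (east, south-east), so E also has a Z-free route”.

The simulation gives 17.0% left in the south run, with orders 1.0 in E and 1.1 in Z. The order in Z is higher than the forecast's.

    E + Z → X (3.420 L mol⁻¹ h⁻¹)
    E + 2 Z → X + Z (0.7740 L² mol⁻² h⁻¹)
    2 Z → Ez (0.9216 L mol⁻¹ h⁻¹)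
    E → Qi (0.1454 h⁻¹)

The south run's crossing share of 42.2% lies well below its Z charge, so at the charge the Z pull is larger than the Z-free pull, and the order reverses once Z has fallen below that share. The path from E to Qi still proves the second chemist right for the south run: E stands at 17.0% at 5.8 h with that path and at 42.8% without it. The first chemist's region is the early north run, whose crossing share is smaller, 8.44%. There the Z-alone view gives 0.193 h for a quarter of the E to become X, and the north run takes 0.198 h.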